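## Retrosynthetic overview

1. Target 25 ⇐ macrocyclic 7E-olefin 24 by a final Schenck ene reaction (C7–OOH, C8=C19).
2. 24 ⇐ acyclic lactone 21 by intramolecular B-alkyl Suzuki coupling (C6–C7); the 14-membered ring is the last ring formed.
3. 21 ⇐ diene acid 14: one Shi epoxidation makes both oxiranes, the acid opens the 3,4-oxirane to the δ-lactone, and C15–CH3 comes from lactone enolate methylation.
4. 14 ⇐ enal 8 + dimethyl malonate 9: the key C1–C15 bond is an intermolecular organocatalytic Michael addition that sets C1; C3=C4 comes from a Wittig reaction.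
5. 8 ⇐ pent-4-yn-1-ol 1 by carboalumination/bromination, isopropenyl addition, Johnson–Claisen rearrangement and Wittig reaction. Ring order: oxiranes → δ-lactone → macrocycle.

Assumption: positions are given in cembrane numbering (C1 carries the C15–C17 propionate unit, lactone C16–O–C3, carbinol C4, hydroperoxide C7, C8=C19, oxirane C11–C12); the target is then the (1R,3R,4S,7R,11S,12S,15S) isomer.

## Route

Step 1
Reactants: 1 pent-4-yn-1-ol
Product: 3 (E)-5-bromo-4-methylpent-4-en-1-ol, via alkenylalane 2 (not isolated)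
Conditions: Me3Al (3 equiv), Cp2ZrCl2 (0.25 equiv), CH2Cl2, 0 °C → rt; then NBS, THF, −30 → 0 °C
Reagents that add atoms: trimethylaluminium C[Al](C)C; N-bromosuccinimide O=C1CCC(=O)N1Br
Why: Zr-catalysed Negishi carboalumination adds CH3 and Al syn across the terminal alkyne with Al at the terminus, and bromodealumination with retention fixes the E-trisubstituted vinyl bromide (C7=C8, C19).

Step 2
Reactants: 3 (E)-5-bromo-4-methylpent-4-en-1-ol
Product: 4 (E)-5-bromo-4-methylpent-4-enal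
Conditions: Dess–Martin periodinane, CH2Cl2, 0 °C → rt
Reagents that add atoms: none
Why: Dess–Martin oxidation takes the primary alcohol to the aldehyde and leaves the vinyl bromide alone.

Step 3
Reactants: 4 (E)-5-bromo-4-methylpent-4-enal
Product: 5 (6E)-7-bromo-2,6-dimethylhepta-1,6-dien-3-ol (racemic)
Conditions: CH2=C(CH3)MgBr, THF, −78 → 0 °C; aq. NH4Cl
Reagents that add atoms: isopropenylmagnesium bromide CC(=C)[Mg]Br
Why: Grignard addition to the aldehyde gives the 2-methylallylic alcohol; its carbinol centre is racemic and is destroyed in step 4.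

Step 4
Reactants: 5 (6E)-7-bromo-2,6-dimethylhepta-1,6-dien-3-ol
Product: 6 ethyl (4E,8E)-9-bromo-4,8-dimethylnona-4,8-dienoate
Conditions: CH3C(OEt)3 (8 equiv), EtCO2H (cat.), 140 °C, EtOH distilled off
Reagents that add atoms: triethyl orthoacetate CCOC(C)(OCC)OCC
Why: the Johnson–Claisen orthoester rearrangement runs through a chair transition state with the chain equatorial, which gives the E-trisubstituted C11=C12 olefin and adds the C14–C1 ester unit.

Step 5
Reactants: 6 ethyl (4E,8E)-9-bromo-4,8-dimethylnona-4,8-dienoate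
Product: 7 (4E,8E)-9-bromo-4,8-dimethylnona-4,8-dienal
Conditions: i-Bu2AlH (1.05 equiv), CH2Cl2, −78 °C; aq. KNaC4H4O6
Reagents that add atoms: none
Why: partial hydride reduction of the ester stops at the tetrahedral aluminate at −78 °C and releases the aldehyde on work-up.

Step 6
Reactants: 7 (4E,8E)-9-bromo-4,8-dimethylnona-4,8-dienal
Product: 8 (2E,6E,10E)-11-bromo-6,10-dimethylundeca-2,6,10-trienal
Conditions: Ph3P=CHCHO (1.2 equiv), toluene, 80 °C
Reagents that add atoms: (triphenylphosphoranylidene)acetaldehyde O=CC=P(c1ccccc1)(c1ccccc1)c1ccccc1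
Why: Wittig olefination with the stabilised formyl ylide gives the E-enal (C1=C2, C3 aldehyde) needed for iminium activation.

Step 7
Reactants: 8 (2E,6E,10E)-11-bromo-6,10-dimethylundeca-2,6,10-trienal; 9 dimethyl malonate
Product: 10 dimethyl 2-[(3R,6E,10E)-11-bromo-6,10-dimethyl-1-oxoundeca-6,10-dien-3-yl]propanedioate
Conditions: (S)-2-{bis[3,5-bis(trifluoromethyl)phenyl](trimethylsilyloxy)methyl}pyrrolidine (10 mol %), 9 (2 equiv), EtOH, 0 °C → rt
Reagents that add atoms: none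
Why: in this iminium-catalysed intermolecular Michael addition the silyloxydiarylmethyl group shields one face of the E-iminium ion, so the malonate adds to the open face of C1 and gives the (R) centre in about 90% ee.

Step 8
Reactants: 10 dimethyl 2-[(3R,6E,10E)-11-bromo-6,10-dimethyl-1-oxoundeca-6,10-dien-3-yl]propanedioate
Product: 11 dimethyl 2-[(2E,5R,8E,12E)-13-bromo-2,8,12-trimethyl-1-oxotrideca-2,8,12-trien-5-yl]propanedioate
Conditions: Ph3P=C(CH3)CHO (1.3 equiv), toluene, 90 °C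
Reagents that add atoms: 2-(triphenylphosphoranylidene)propanal CC(C=O)=P(c1ccccc1)(c1ccccc1)c1ccccc1
Why: Wittig olefination with the stabilised α-methyl ylide gives the E-trisubstituted C3=C4 enal (C18 methyl, C5 aldehyde); the ylide is too weak a base to touch the malonate.

Step 9
Reactants: 11 dimethyl 2-[(2E,5R,8E,12E)-13-bromo-2,8,12-trimethyl-1-oxotrideca-2,8,12-trien-5-yl]propanedioate
Product: 12 dimethyl 2-[(2E,5R,8E,12E)-13-bromo-1-hydroxy-2,8,12-trimethyltrideca-2,8,12-trien-5-yl]propanedioate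
Conditions: NaBH4, CeCl3·7H2O, MeOH, −40 °C
Reagents that add atoms: none
Why: Luche reduction gives clean 1,2-reduction of the enal to the allylic alcohol and does not reduce the esters.

Step 10
Reactants: 12 dimethyl 2-[(2E,5R,8E,12E)-13-bromo-1-hydroxy-2,8,12-trimethyltrideca-2,8,12-trien-5-yl]propanedioate
Product: 13 methyl (3R,6E,10E)-11-bromo-3-[(2E)-4-hydroxy-3-methylbut-2-en-1-yl]-6,10-dimethylundeca-6,10-dienoate
Conditions: LiCl (3 equiv), H2O (2 equiv), DMSO, 150 °C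
Reagents that add atoms: none
Why: Krapcho dealkoxycarbonylation removes one ester by chloride attack on its methyl group and loss of CO2, leaving the C15H2–C16 ester; no epoxide is present yet.

Step 11
Reactants: 13 methyl (3R,6E,10E)-11-bromo-3-[(2E)-4-hydroxy-3-methylbut-2-en-1-yl]-6,10-dimethylundeca-6,10-dienoate
Product: 14 (3R,6E,10E)-11-bromo-3-[(2E)-4-hydroxy-3-methylbut-2-en-1-yl]-6,10-dimethylundeca-6,10-dienoic acid
Conditions: LiOH·H2O (3 equiv), THF/MeOH/H2O, rt; 1 M HCl to pH 3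
Reagents that add atoms: lithium hydroxide [Li+].[OH-]
Why: saponification is done before any epoxide exists, so no Payne rearrangement or epoxide opening can interfere.

Step 12
Reactants: 14 (3R,6E,10E)-11-bromo-3-[(2E)-4-hydroxy-3-methylbut-2-en-1-yl]-6,10-dimethylundeca-6,10-dienoic acid
Product: 16 (4R,6R)-4-(2-{(2S,3S)-3-[(3E)-4-bromo-3-methylbut-3-en-1-yl]-2-methyloxiran-2-yl}ethyl)-6-[(2S)-1,2-dihydroxypropan-2-yl]oxan-2-one, via bis-epoxy acid 15 (not isolated)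
Conditions: 1,2:4,5-di-O-isopropylidene-β-L-erythro-2,3-hexodiulo-2,6-pyranose (L-fructose-derived Shi ketone, 0.6 equiv), KHSO5 (as 2KHSO5·KHSO4·K2SO4, 4 equiv), K2CO3, Bu4NHSO4 (cat.), MeCN/CH2(OMe)2/aq. Na2B4O7–Na2EDTA, pH 10.5, 0 °C; acidify to pH 4, extract; then Ti(OiPr)4 (1.5 equiv), CH2Cl2, rt
Reagents that add atoms: potassium peroxymonosulfate [K+].[O-]S(=O)(=O)OO
Why: in the Shi epoxidation the chiral dioxirane attacks both E-trisubstituted olefins on the same face through the spiro transition state to give the (3S,4S) and (11S,12S) oxiranes (the bromoalkene is too electron-poor to react), and the Ti-bound 2,3-epoxy alcohol is then opened by the tethered acid at C3 (6-exo, SN2 inversion) to give the δ-lactone with C3 (R) and the C4 (S) tertiary alcohol.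

Step 13
Reactants: 16 (4R,6R)-4-(2-{(2S,3S)-3-[(3E)-4-bromo-3-methylbut-3-en-1-yl]-2-methyloxiran-2-yl}ethyl)-6-[(2S)-1,2-dihydroxypropan-2-yl]oxan-2-one
Product: 17 (4R,6R)-4-(2-{(2S,3S)-3-[(3E)-4-bromo-3-methylbut-3-en-1-yl]-2-methyloxiran-2-yl}ethyl)-6-[(2R)-2-hydroxy-1-oxopropan-2-yl]oxan-2-one
Conditions: IBX (1.5 equiv), DMSO, rt
Reagents that add atoms: none
Why: IBX oxidises the primary alcohol of the 1,2-diol to the aldehyde without glycol cleavage and cannot oxidise the tertiary alcohol (the descriptor change at C4 is only a priority change).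

Step 14
Reactants: 17 (4R,6R)-4-(2-{(2S,3S)-3-[(3E)-4-bromo-3-methylbut-3-en-1-yl]-2-methyloxiran-2-yl}ethyl)-6-[(2R)-2-hydroxy-1-oxopropan-2-yl]oxan-2-one
Product: 18 (4R,6R)-4-(2-{(2S,3S)-3-[(3E)-4-bromo-3-methylbut-3-en-1-yl]-2-methyloxiran-2-yl}ethyl)-6-[(2S)-2-hydroxybut-3-en-2-yl]oxan-2-one
Conditions: Ph3PCH3Br (3 equiv), KN(SiMe3)2 (2.8 equiv), THF, 0 °C; add 17 at −78 → 0 °C
Reagents that add atoms: methyltriphenylphosphonium bromide C[P+](c1ccccc1)(c1ccccc1)c1ccccc1.[Br-]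
Why: Wittig methylenation of the non-enolisable aldehyde is much faster at low temperature than attack on the lactone and installs C6 as a vinyl group on C4.

Step 15
Reactants: 18 (4R,6R)-4-(2-{(2S,3S)-3-[(3E)-4-bromo-3-methylbut-3-en-1-yl]-2-methyloxiran-2-yl}ethyl)-6-[(2S)-2-hydroxybut-3-en-2-yl]oxan-2-one
Product: 19 (4R,6R)-4-(2-{(2S,3S)-3-[(3E)-4-bromo-3-methylbut-3-en-1-yl]-2-methyloxiran-2-yl}ethyl)-6-[(2S)-2-(triethylsilyloxy)but-3-en-2-yl]oxan-2-one
Conditions: Et3SiOTf (1.5 equiv), 2,6-lutidine (3 equiv), CH2Cl2, −78 → 0 °C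
Reagents that add atoms: triethylsilyl trifluoromethanesulfonate CC[Si](CC)(CC)OS(=O)(=O)C(F)(F)F
Why: silylation with the silyl triflate protects the hindered tertiary alcohol so that the enolate, borane and palladium steps meet no free OH.

Step 16
Reactants: 19 (4R,6R)-4-(2-{(2S,3S)-3-[(3E)-4-bromo-3-methylbut-3-en-1-yl]-2-methyloxiran-2-yl}ethyl)-6-[(2S)-2-(triethylsilyloxy)but-3-en-2-yl]oxan-2-one
Product: 21 (3S,4R,6R)-4-(2-{(2S,3S)-3-[(3E)-4-bromo-3-methylbut-3-en-1-yl]-2-methyloxiran-2-yl}ethyl)-3-methyl-6-[(2S)-2-(triethylsilyloxy)but-3-en-2-yl]oxan-2-one, via lithium enolate 20 (not isolated)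
Conditions: LiN(i-Pr)2 (1.2 equiv), THF, −78 °C; MeI (5 equiv), −78 → −40 °C
Reagents that add atoms: iodomethane CI
Why: in this kinetic lactone enolate alkylation MeI approaches anti to the neighbouring C1 substituent and gives the 3,4-trans lactone, C15 (S), which is also the thermodynamically preferred epimer.

Step 17
Reactants: 21 (3S,4R,6R)-4-(2-{(2S,3S)-3-[(3E)-4-bromo-3-methylbut-3-en-1-yl]-2-methyloxiran-2-yl}ethyl)-3-methyl-6-[(2S)-2-(triethylsilyloxy)but-3-en-2-yl]oxan-2-one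
Product: 23 (1R,3R,4S,7E,11S,12S,15S)-11,12-epoxy-4-(triethylsilyloxy)cembr-7-en-16,3-olide, via B-alkylborane 22 (not isolated)
Conditions: 9-BBN-H (2.5 equiv), THF, 0 °C → rt; then slow addition to Pd(dppf)Cl2 (15 mol %), AsPh3 (30 mol %), Cs2CO3 (3 equiv), DMF/THF/H2O, 50 °C, 1 mM; pH 4 work-up
Reagents that add atoms: none
Why: anti-Markovnikov hydroboration of the vinyl group followed by intramolecular B-alkyl Suzuki–Miyaura coupling under high dilution forms C6–C7 with retention of the vinyl bromide geometry, closing the 14-membered ring as the 7E-olefin.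

Step 18
Reactants: 23 (1R,3R,4S,7E,11S,12S,15S)-11,12-epoxy-4-(triethylsilyloxy)cembr-7-en-16,3-olide
Product: 24 (1R,3R,4S,7E,11S,12S,15S)-11,12-epoxy-4-hydroxycembr-7-en-16,3-olide
Conditions: Bu4NF/AcOH (1:1, 3 equiv), THF, rt
Reagents that add atoms: none
Why: buffered fluoride desilylation frees the tertiary alcohol without opening the oxirane or the lactone.

Step 19
Reactants: 24 (1R,3R,4S,7E,11S,12S,15S)-11,12-epoxy-4-hydroxycembr-7-en-16,3-olide
Product: 25 (1R,3R,4S,7R,11S,12S,15S)-11,12-epoxy-7-hydroperoxy-4-hydroxycembr-8(19)-en-16,3-olide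
Conditions: O2, tetraphenylporphyrin (1 mol %), visible light, CH2Cl2, 0 °C; no reductive work-up; HPLC
Reagents that add atoms: dioxygen O=O
Why: in the Schenck ene reaction singlet oxygen adds to C7 of the only olefin with hydrogen abstraction from C19 on the more crowded side (cis effect), and C7 is set by attack on the exposed peripheral face of the lactone-bridged macrocycle; this is substrate control, so the 7R isomer must be separated from the C7 epimer and the C8 hydroperoxide.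

## Compound list

1 | pent-4-yn-1-ol | C#CCCCO | starting material
2 | [(1E)-5-(dimethylalumanyloxy)-2-methylpent-1-en-1-yl]dimethylalane | C[Al](C)/C=C(\C)CCCO[Al](C)C | intermediate
3 | (E)-5-bromo-4-methylpent-4-en-1-ol | OCCC/C(C)=C/Br | intermediate
4 | (E)-5-bromo-4-methylpent-4-enal | O=CCC/C(C)=C/Br | intermediate
5 | (6E)-7-bromo-2,6-dimethylhepta-1,6-dien-3-ol (racemic) | C=C(C)C(O)CC/C(C)=C/Br | intermediate
6 | ethyl (4E,8E)-9-bromo-4,8-dimethylnona-4,8-dienoate | CCOC(=O)CC/C(C)=C/CC/C(C)=C/Br | intermediate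
7 | (4E,8E)-9-bromo-4,8-dimethylnona-4,8-dienal | O=CCC/C(C)=C/CC/C(C)=C/Br | intermediate
8 | (2E,6E,10E)-11-bromo-6,10-dimethylundeca-2,6,10-trienal | O=C/C=C/CC/C(C)=C/CC/C(C)=C/Br | intermediate
9 | dimethyl malonate | COC(=O)CC(=O)OC | starting material
10 | dimethyl 2-[(3R,6E,10E)-11-bromo-6,10-dimethyl-1-oxoundeca-6,10-dien-3-yl]propanedioate | COC(=O)C(C(=O)OC)[C@@H](CC=O)CC/C(C)=C/CC/C(C)=C/Br | intermediate
11 | dimethyl 2-[(2E,5R,8E,12E)-13-bromo-2,8,12-trimethyl-1-oxotrideca-2,8,12-trien-5-yl]propanedioate | COC(=O)C(C(=O)OC)[C@@H](C/C=C(\C)C=O)CC/C(C)=C/CC/C(C)=C/Br | intermediate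
12 | dimethyl 2-[(2E,5R,8E,12E)-13-bromo-1-hydroxy-2,8,12-trimethyltrideca-2,8,12-trien-5-yl]propanedioate | COC(=O)C(C(=O)OC)[C@@H](C/C=C(\C)CO)CC/C(C)=C/CC/C(C)=C/Br | intermediate
13 | methyl (3R,6E,10E)-11-bromo-3-[(2E)-4-hydroxy-3-methylbut-2-en-1-yl]-6,10-dimethylundeca-6,10-dienoate | COC(=O)C[C@@H](C/C=C(\C)CO)CC/C(C)=C/CC/C(C)=C/Br | intermediate
14 | (3R,6E,10E)-11-bromo-3-[(2E)-4-hydroxy-3-methylbut-2-en-1-yl]-6,10-dimethylundeca-6,10-dienoic acid | OC(=O)C[C@@H](C/C=C(\C)CO)CC/C(C)=C/CC/C(C)=C/Br | intermediate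
15 | (3R)-5-{(2S,3S)-3-[(3E)-4-bromo-3-methylbut-3-en-1-yl]-2-methyloxiran-2-yl}-3-{[(2S,3S)-3-(hydroxymethyl)-3-methyloxiran-2-yl]methyl}pentanoic acid | OC(=O)C[C@@H](C[C@@H]1O[C@@]1(C)CO)CC[C@]1(C)O[C@H]1CC/C(C)=C/Br | intermediate
16 | (4R,6R)-4-(2-{(2S,3S)-3-[(3E)-4-bromo-3-methylbut-3-en-1-yl]-2-methyloxiran-2-yl}ethyl)-6-[(2S)-1,2-dihydroxypropan-2-yl]oxan-2-one | O=C1C[C@H](CC[C@]2(C)O[C@H]2CC/C(C)=C/Br)C[C@@H](O1)[C@@](C)(O)CO | intermediate
17 | (4R,6R)-4-(2-{(2S,3S)-3-[(3E)-4-bromo-3-methylbut-3-en-1-yl]-2-methyloxiran-2-yl}ethyl)-6-[(2R)-2-hydroxy-1-oxopropan-2-yl]oxan-2-one | O=C1C[C@H](CC[C@]2(C)O[C@H]2CC/C(C)=C/Br)C[C@@H](O1)[C@@](C)(O)C=O | intermediate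
18 | (4R,6R)-4-(2-{(2S,3S)-3-[(3E)-4-bromo-3-methylbut-3-en-1-yl]-2-methyloxiran-2-yl}ethyl)-6-[(2S)-2-hydroxybut-3-en-2-yl]oxan-2-one | O=C1C[C@H](CC[C@]2(C)O[C@H]2CC/C(C)=C/Br)C[C@@H](O1)[C@@](C)(O)C=C | intermediate
19 | (4R,6R)-4-(2-{(2S,3S)-3-[(3E)-4-bromo-3-methylbut-3-en-1-yl]-2-methyloxiran-2-yl}ethyl)-6-[(2S)-2-(triethylsilyloxy)but-3-en-2-yl]oxan-2-one | O=C1C[C@H](CC[C@]2(C)O[C@H]2CC/C(C)=C/Br)C[C@@H](O1)[C@@](C)(O[Si](CC)(CC)CC)C=C | intermediate
20 | lithium enolate of 19 (lithium (4R,6R)-3,4-dihydro-2H-pyran-6-olate form) | [Li+].[O-]C1=C[C@H](CC[C@]2(C)O[C@H]2CC/C(C)=C/Br)C[C@@H](O1)[C@@](C)(O[Si](CC)(CC)CC)C=C | intermediate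
21 | (3S,4R,6R)-4-(2-{(2S,3S)-3-[(3E)-4-bromo-3-methylbut-3-en-1-yl]-2-methyloxiran-2-yl}ethyl)-3-methyl-6-[(2S)-2-(triethylsilyloxy)but-3-en-2-yl]oxan-2-one | O=C1[C@@H](C)[C@H](CC[C@]2(C)O[C@H]2CC/C(C)=C/Br)C[C@@H](O1)[C@@](C)(O[Si](CC)(CC)CC)C=C | intermediate
22 | (3S,4R,6R)-6-[(2S)-4-(9-borabicyclo[3.3.1]nonan-9-yl)-2-(triethylsilyloxy)butan-2-yl]-4-(2-{(2S,3S)-3-[(3E)-4-bromo-3-methylbut-3-en-1-yl]-2-methyloxiran-2-yl}ethyl)-3-methyloxan-2-one | O=C1[C@@H](C)[C@H](CC[C@]2(C)O[C@H]2CC/C(C)=C/Br)C[C@@H](O1)[C@@](C)(O[Si](CC)(CC)CC)CCB1C2CCCC1CCC2 | intermediate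
23 | (1R,3R,4S,7E,11S,12S,15S)-11,12-epoxy-4-(triethylsilyloxy)cembr-7-en-16,3-olide | C1/C=C(\C)CC[C@@H]2O[C@@]2(C)CC[C@@H]2C[C@@H](OC(=O)[C@H]2C)[C@@](C)(O[Si](CC)(CC)CC)C1 | intermediate
24 | (1R,3R,4S,7E,11S,12S,15S)-11,12-epoxy-4-hydroxycembr-7-en-16,3-olide | C1/C=C(\C)CC[C@@H]2O[C@@]2(C)CC[C@@H]2C[C@@H](OC(=O)[C@H]2C)[C@@](C)(O)C1 | intermediate
25 | (1R,3R,4S,7R,11S,12S,15S)-11,12-epoxy-7-hydroperoxy-4-hydroxycembr-8(19)-en-16,3-olide | C=C1CC[C@@H]2O[C@@]2(C)CC[C@@H]2C[C@@H](OC(=O)[C@H]2C)[C@@](C)(O)CC[C@H]1OO | target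

## Step count and risks

Total steps: 19. Longest linear sequence: 19 steps (1 → 25); dimethyl malonate 9 enters at step 7. Minor diastereomers from the roughly 90% ee Michael step and the two epoxidations are removed by chromatography at 16.

**Step 19 (most likely to fail).** The ene reaction can give the C8 tertiary hydroperoxide and the C7 epimer beside 25, and nothing but the macrocycle controls the face. The fallback sets out from 24 and comes back at 25. The ene mixture from 24 is separated, and the C7-epimeric hydroperoxide (1R,3R,4S,7S,11S,12S,15S)-11,12-epoxy-7-hydroperoxy-4-hydroxycembr-8(19)-en-16,3-olide F1 is reduced with PPh3 (CH2Cl2, 0 °C) to the (7S)-allylic alcohol F2. The secondary alcohol is converted selectively with MsCl/Et3N (CH2Cl2, −40 °C) into the 7-methanesulfonate F3, which is displaced with anhydrous H2O2 in Et2O (−78 → −20 °C). This SN2 inversion gives 25, so C7 is fixed by substitution and not by the face selectivity of the ene reaction; the SN2′ isomer, if formed, is removed by HPLC.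

**Step 17.** The macrocyclic B-alkyl Suzuki coupling may lose material to protodeboronation, oligomers or lactone hydrolysis. The fallback sets out from 21 and comes back at 23. Hydroboration of 21 to 22 followed by oxidation with NaBO3·4H2O (THF/H2O, rt) gives the primary alcohol (3S,4R,6R)-4-(2-{(2S,3S)-3-[(3E)-4-bromo-3-methylbut-3-en-1-yl]-2-methyloxiran-2-yl}ethyl)-6-[(2S)-4-hydroxy-2-(triethylsilyloxy)butan-2-yl]-3-methyloxan-2-one F4. I2/PPh3/imidazole (CH2Cl2, 0 °C) converts it into the primary iodide F5, and zinc insertion (Zn dust, LiCl, THF, 30 °C) gives the alkylzinc iodide F6. F6 is cyclised onto the vinyl bromide under high dilution by Negishi coupling (Pd(OAc)2, 2-dicyclohexylphosphino-2′,6′-dimethoxybiphenyl, THF, 40 °C) to give 23; the organozinc tolerates the lactone and the oxirane and needs no aqueous base.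

**Step 12.** The double Shi epoxidation may give too low a face selectivity at the allylic-alcohol olefin, or the free acid may disturb the epoxidation or the regiochemistry of ring closure. The fallback sets out from 13 and comes back at 15. Katsuki–Sharpless epoxidation of ester 13 (Ti(OiPr)4, L-(+)-diethyl tartrate, t-BuOOH, 4 Å MS, CH2Cl2, −20 °C) gives methyl (3R,6E,10E)-11-bromo-3-{[(2S,3S)-3-(hydroxymethyl)-3-methyloxiran-2-yl]methyl}-6,10-dimethylundeca-6,10-dienoate F7 with hydroxyl-directed reagent control at C3/C4. The remaining isolated olefin is then epoxidised with the same L-fructose-derived ketone and KHSO5 to give the bis-epoxy methyl ester F8. Brief saponification (LiOH, THF/H2O, 0 °C; HCl to pH 4) liberates acid 15, which is lactonised with Ti(OiPr)4 as in step 12.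

Further compounds
F1 | step 19 | (1R,3R,4S,7S,11S,12S,15S)-11,12-epoxy-7-hydroperoxy-4-hydroxycembr-8(19)-en-16,3-olide | C=C1CC[C@@H]2O[C@@]2(C)CC[C@@H]2C[C@@H](OC(=O)[C@H]2C)[C@@](C)(O)CC[C@@H]1OO
F2 | step 19 | (1R,3R,4S,7S,11S,12S,15S)-11,12-epoxy-4,7-dihydroxycembr-8(19)-en-16,3-olide | C=C1CC[C@@H]2O[C@@]2(C)CC[C@@H]2C[C@@H](OC(=O)[C@H]2C)[C@@](C)(O)CC[C@@H]1O
F3 | step 19 | (1R,3R,4S,7S,11S,12S,15S)-11,12-epoxy-4-hydroxy-7-(methanesulfonyloxy)cembr-8(19)-en-16,3-olide | C=C1CC[C@@H]2O[C@@]2(C)CC[C@@H]2C[C@@H](OC(=O)[C@H]2C)[C@@](C)(O)CC[C@@H]1OS(C)(=O)=O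
F4 | step 17 | (3S,4R,6R)-4-(2-{(2S,3S)-3-[(3E)-4-bromo-3-methylbut-3-en-1-yl]-2-methyloxiran-2-yl}ethyl)-6-[(2S)-4-hydroxy-2-(triethylsilyloxy)butan-2-yl]-3-methyloxan-2-one | O=C1[C@@H](C)[C@H](CC[C@]2(C)O[C@H]2CC/C(C)=C/Br)C[C@@H](O1)[C@@](C)(O[Si](CC)(CC)CC)CCO
F5 | step 17 | (3S,4R,6R)-4-(2-{(2S,3S)-3-[(3E)-4-bromo-3-methylbut-3-en-1-yl]-2-methyloxiran-2-yl}ethyl)-6-[(2S)-4-iodo-2-(triethylsilyloxy)butan-2-yl]-3-methyloxan-2-one | O=C1[C@@H](C)[C@H](CC[C@]2(C)O[C@H]2CC/C(C)=C/Br)C[C@@H](O1)[C@@](C)(O[Si](CC)(CC)CC)CCI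
F6 | step 17 | alkylzinc iodide from F5 ({(3S)-3-[(2R,4R,5S)-4-(2-{(2S,3S)-3-[(3E)-4-bromo-3-methylbut-3-en-1-yl]-2-methyloxiran-2-yl}ethyl)-5-methyl-6-oxooxan-2-yl]-3-(triethylsilyloxy)butyl}zinc iodide) | O=C1[C@@H](C)[C@H](CC[C@]2(C)O[C@H]2CC/C(C)=C/Br)C[C@@H](O1)[C@@](C)(O[Si](CC)(CC)CC)CC[Zn]I
F7 | step 12 | methyl (3R,6E,10E)-11-bromo-3-{[(2S,3S)-3-(hydroxymethyl)-3-methyloxiran-2-yl]methyl}-6,10-dimethylundeca-6,10-dienoate | COC(=O)C[C@@H](C[C@@H]1O[C@@]1(C)CO)CC/C(C)=C/CC/C(C)=C/Br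
F8 | step 12 | methyl (3R)-5-{(2S,3S)-3-[(3E)-4-bromo-3-methylbut-3-en-1-yl]-2-methyloxiran-2-yl}-3-{[(2S,3S)-3-(hydroxymethyl)-3-methyloxiran-2-yl]methyl}pentanoate | COC(=O)C[C@@H](C[C@@H]1O[C@@]1(C)CO)CC[C@]1(C)O[C@H]1CC/C(C)=C/Br
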